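**Retrosynthetic overview**
1. Target 8 ⇒ alkyne triol 6 + 2-iodoaniline 7: the 2,3-disubstituted indole (ring B) is closed last by Larock heteroannulation, the alkyne serving as a masked indol-2-yl.
2. 6 ⇒ alkynyl epoxy alcohol 4 + indole 5 (ring A, bought): invertive opening at the propargylic oxirane carbon sets the methine centre.
3. 4 ⇒ enyne diol 3: Sharpless asymmetric epoxidation; its two C–O bonds are the source of both stereocentres (C2 kept, C3 inverted in the opening).
4. 3 ⇒ but-3-yn-1-ol 1 + (E)-3-iodoprop-2-en-1-ol 2 by Sonogashira coupling.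
5. Ring order: oxirane (made, then opened), then the pyrrole ring of indole B (closed by C–N reductive elimination).

Assumption: the SMILES is read as (2S,3S), carbinol carbon S and bis-indolyl methine S; 2 and D-(−)-diethyl tartrate are taken as catalogue chemicals.

**Step 1**
Reactants: 1 but-3-yn-1-ol; 2 (E)-3-iodoprop-2-en-1-ol
Product: 3 (2E)-hept-2-en-4-yne-1,7-diol
Conditions: PdCl2(PPh3)2 (2 mol%), CuI (4 mol%), Et3N, THF, rt
Reagents that add atoms: none
Why: Sonogashira coupling of a vinyl iodide with a terminal alkyne keeps the E geometry and tolerates both free primary alcohols.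

**Step 2**
Reactants: 3 (2E)-hept-2-en-4-yne-1,7-diol
Product: 4 [(2R,3R)-3-(4-hydroxybut-1-yn-1-yl)oxiran-2-yl]methanol
Conditions: Ti(OiPr)4 (15 mol%), D-(−)-diethyl tartrate (18 mol%), anhydrous t-BuOOH in decane, 4 Å MS, CH2Cl2, −20 °C; non-aqueous work-up
Reagents that add atoms: tert-butyl hydroperoxide, CC(C)(C)OO
Why: Sharpless asymmetric epoxidation, in which the chiral catalyst formed from Ti(OiPr)4 and D-(−)-diethyl tartrate binds the allylic hydroxyl and delivers the peroxide oxygen to the alkene face that gives the (2R,3R)-trans-epoxide from an E-allylic alcohol (E-enynols are established substrates), while the remote primary alcohol, held away by the rigid enyne spacer, cannot chelate the metal.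

**Step 3**
Reactants: 4 [(2R,3R)-3-(4-hydroxybut-1-yn-1-yl)oxiran-2-yl]methanol; 5 1H-indole
Product: 6 (2S,3R)-3-(1H-indol-3-yl)hept-4-yne-1,2,7-triol
Conditions: InBr3 (10 mol%), excess indole, CH2Cl2, 0 °C to rt
Reagents that add atoms: none
Why: Proposed new method: InBr3 (trivalent indium) binds the oxirane oxygen and the neighbouring CH2OH in a five-membered chelate, the C3–O bond is the one that lengthens because the developing positive charge is propargylic (alkyne-stabilised) whereas C2 is deactivated by the adjacent C–O dipole, and indole C3 attacks oxirane C3 anti to the departing oxygen in a loose SN2 transition state, so C3 is inverted (its descriptor stays R because the substituent priorities change), C2 keeps its oxygen as 2S and the reaction is a pure addition of the two partners; the closest known reaction types are the InBr3-catalysed invertive Friedel–Crafts opening of enantiopure aryl oxiranes by indoles at the benzylic carbon and the Lewis-acid-templated C3-selective opening of 2,3-epoxy alcohols by heteroatom nucleophiles, neither shown for an alkynyl 2,3-epoxy alcohol with a carbon nucleophile.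

**Step 4**
Reactants: 6 (2S,3R)-3-(1H-indol-3-yl)hept-4-yne-1,2,7-triol; 7 2-iodoaniline
Product: 8 (2S,3S)-3-[3-(2-hydroxyethyl)-1H-indol-2-yl]-3-(1H-indol-3-yl)propane-1,2-diol (colletotryptin B)
Conditions: Pd(OAc)2 (5 mol%), LiCl, K2CO3, DMF, 100 °C, slight excess of the iodoaniline
Reagents that add atoms: none
Why: Larock heteroannulation, in which zerovalent palladium inserts into the C–I bond, the aryl group adds to the less hindered alkyne carbon (the one bearing CH2CH2OH) with palladium on the carbon next to the branched substituent, and C–N reductive elimination closes the pyrrole ring, so the branched group ends at C2 and the hydroxyethyl at C3 with neither stereocentre touched (the methine descriptor changes from R to S only because the alkyne carbon becomes the higher-ranked indol-2-yl).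

**Compound list**
1 | but-3-yn-1-ol | C#CCCO | starting material
2 | (E)-3-iodoprop-2-en-1-ol | OC/C=C/I | starting material
3 | (2E)-hept-2-en-4-yne-1,7-diol | OC/C=C/C#CCCO | intermediate
4 | [(2R,3R)-3-(4-hydroxybut-1-yn-1-yl)oxiran-2-yl]methanol | OCCC#C[C@H]1O[C@@H]1CO | intermediate
5 | 1H-indole | c1ccc2[nH]ccc2c1 | starting material
6 | (2S,3R)-3-(1H-indol-3-yl)hept-4-yne-1,2,7-triol | OCCC#C[C@H](c1c[nH]c2ccccc12)[C@H](O)CO | intermediate
7 | 2-iodoaniline | Nc1ccccc1I | starting material
8 | (2S,3S)-3-[3-(2-hydroxyethyl)-1H-indol-2-yl]-3-(1H-indol-3-yl)propane-1,2-diol (colletotryptin B) | OCCc1c([C@H](c2c[nH]c3ccccc23)[C@H](O)CO)[nH]c2ccccc12 | target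

**Totals**
Total step count: 4. Longest linear sequence: 4 steps (1 → 3 → 4 → 6 → 8).

**Three steps most likely to fail**

Step 3 (the proposed new method). The risks are partial ionisation to a propargylic cation (loss of stereospecificity), attack at the alkyne terminus to give an allene, and Lewis-acid activation of the alkyne. The fallback uses known organocatalysis, sets out from 3 and comes back at 6. Activated MnO2 in CH2Cl2 oxidises only the allylic alcohol of 3 to (2E)-7-hydroxyhept-2-en-4-ynal F1. Iminium-catalysed Friedel–Crafts addition of indole 5 then gives (3R)-7-hydroxy-3-(1H-indol-3-yl)hept-4-ynal F2; the catalyst is the (2R,5R) enantiomer of the second-generation MacMillan imidazolidinone (5-benzyl-2-tert-butyl-3-methylimidazolidin-4-one, TFA salt, 20 mol%, CH2Cl2/i-PrOH, −50 °C), the antipode being chosen by analogy with the facial selectivity known for simple enals. D-Proline-catalysed α-aminoxylation with nitrosobenzene gives (2S,3R)-2-(anilinooxy)-7-hydroxy-3-(1H-indol-3-yl)hept-4-ynal F3, which is not isolated, and NaBH4 in the same pot reduces it to (2S,3R)-2-(anilinooxy)-3-(1H-indol-3-yl)hept-4-yne-1,7-diol F4. Zn/AcOH finally cleaves the N–O bond to give 6. Both stereocentres are then set by catalyst control, and the C2–O bond is made by enamine catalysis in place of the epoxide.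

Step 4. The risks are incomplete regiocontrol for a dialkyl alkyne (the free 7-OH may coordinate palladium and steer it to the wrong carbon) and sluggish turnover with a chelating triol. The fallback sets out from 6 and comes back at 8, and makes the annulation purely sterically controlled. Excess TBSCl with imidazole in DMF gives 3-{(2S,3R)-1,2,7-tris[(tert-butyldimethylsilyl)oxy]hept-4-yn-3-yl}-1H-indole F5. Larock annulation of this silyl ether with 7 (Pd(OAc)2, LiCl, K2CO3, DMF, 100 °C) gives 2-{(1S,2S)-2,3-bis[(tert-butyldimethylsilyl)oxy]-1-(1H-indol-3-yl)propyl}-3-{2-[(tert-butyldimethylsilyl)oxy]ethyl}-1H-indole F6, and TBAF in THF then gives 8.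

Step 2. The risks are slow epoxidation of the electron-poor enyne alkene, interference by the second hydroxyl, and loss of the small water-soluble epoxy diol on isolation. The fallback sets out from 1 and comes back at 4, and gives a lipophilic mono-alcohol substrate that tolerates aqueous work-up. TBSCl and imidazole in CH2Cl2 give tert-butyl(but-3-yn-1-yloxy)dimethylsilane F7, and Sonogashira coupling of this with 2 under the step 1 conditions gives (2E)-7-[(tert-butyldimethylsilyl)oxy]hept-2-en-4-yn-1-ol F8. The same Ti(OiPr)4/D-(−)-diethyl tartrate/t-BuOOH epoxidation gives [(2R,3R)-3-{4-[(tert-butyldimethylsilyl)oxy]but-1-yn-1-yl}oxiran-2-yl]methanol F9, and TBAF buffered with AcOH in THF at 0 °C then gives 4, purified by direct chromatography.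

**Further compounds**
F1 | step 3 | (2E)-7-hydroxyhept-2-en-4-ynal | O=C/C=C/C#CCCO
F2 | step 3 | (3R)-7-hydroxy-3-(1H-indol-3-yl)hept-4-ynal | OCCC#C[C@H](c1c[nH]c2ccccc12)CC=O
F3 | step 3 | (2S,3R)-2-(anilinooxy)-7-hydroxy-3-(1H-indol-3-yl)hept-4-ynal | OCCC#C[C@H](c1c[nH]c2ccccc12)[C@H](ONc1ccccc1)C=O
F4 | step 3 | (2S,3R)-2-(anilinooxy)-3-(1H-indol-3-yl)hept-4-yne-1,7-diol | OCCC#C[C@H](c1c[nH]c2ccccc12)[C@H](ONc1ccccc1)CO
F5 | step 4 | 3-{(2S,3R)-1,2,7-tris[(tert-butyldimethylsilyl)oxy]hept-4-yn-3-yl}-1H-indole | CC(C)(C)[Si](C)(C)OCCC#C[C@H](c1c[nH]c2ccccc12)[C@H](O[Si](C)(C)C(C)(C)C)CO[Si](C)(C)C(C)(C)C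
F6 | step 4 | 2-{(1S,2S)-2,3-bis[(tert-butyldimethylsilyl)oxy]-1-(1H-indol-3-yl)propyl}-3-{2-[(tert-butyldimethylsilyl)oxy]ethyl}-1H-indole | CC(C)(C)[Si](C)(C)OCCc1c([C@H](c2c[nH]c3ccccc23)[C@H](O[Si](C)(C)C(C)(C)C)CO[Si](C)(C)C(C)(C)C)[nH]c2ccccc12
F7 | step 2 | tert-butyl(but-3-yn-1-yloxy)dimethylsilane | C#CCCO[Si](C)(C)C(C)(C)C
F8 | step 2 | (2E)-7-[(tert-butyldimethylsilyl)oxy]hept-2-en-4-yn-1-ol | OC/C=C/C#CCCO[Si](C)(C)C(C)(C)C
F9 | step 2 | [(2R,3R)-3-{4-[(tert-butyldimethylsilyl)oxy]but-1-yn-1-yl}oxiran-2-yl]methanol | CC(C)(C)[Si](C)(C)OCCC#C[C@H]1O[C@@H]1CO
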